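**Retrosynthetic overview**
1. Target 25 ⇐ global debenzylation of 24. The flavonol pyranone ring is built last (Claisen–Schmidt, then Algar–Flynn–Oyamada) on the formyl group ortho to the flavan-4-yl substituent (20 + 21).
2. Flavan stereotriad ⇐ hydroboration–oxidation of (2S)-2,4-diaryl-2H-chromene 16. C2 ⇐ catalytic enantioselective aryl transfer from 15 to the benzopyrylium ion of chromene acetal 14 ⇐ coumarin 12.
3. Pyran ring of the flavan unit ⇐ 4-arylcoumarin 10 ⇐ 5 → 6 ring expansion of spiro-butenolide dienone 9, made by oxidative dearomatisation of phenol acid 8.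
4. Enabling feature: the flavan A ring is 5-deoxy and its only hydroxyl (O7) is para to C4a. C4a can therefore become the sp3 spiro carbon of a cross-conjugated dienone (C7=O), and the lactone oxygen O1 can move to the adjacent C8a.
5. 8 ⇐ Suzuki coupling of (Z)-β-boryl acrylate 6 (from alkynoate 5 = 3 + 4) with bromo-aldehyde 2 (from 1). Ring order: spirolactone → flavan pyran ring → flavonol pyranone ring.

Key step: step 6

Remark (assumption): compounds 10–16 carry a hindered C4–aryl bond and may exist as slowly interconverting rotamers; they are drawn without axial descriptors because this element vanishes when C4 becomes sp3 in step 12, and the catalyst enantiomer in step 11 is taken to be the one that delivers the aryl group to the Re face of C2.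

**Route**

Step 1
Reactants: 1 3,4,5-tris(benzyloxy)benzaldehyde
Product: 2 2-bromo-3,4,5-tris(benzyloxy)benzaldehyde
Conditions: NBS (1.05 equiv), MeCN, rt, dark
Reagents that add atoms: N-bromosuccinimide O=C1CCC(=O)N1Br
Why: Electrophilic aromatic bromination; the two free ring positions are equivalent and activated ortho/para by OBn, so mono-bromination next to the formyl group should be clean.

Step 2
Reactants: 3 tert-butyl(4-iodophenoxy)dimethylsilane; 4 methyl propiolate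
Product: 5 methyl 3-{4-[(tert-butyldimethylsilyl)oxy]phenyl}prop-2-ynoate
Conditions: Pd(PPh3)2Cl2 (2 mol%), CuI (4 mol%), K2CO3, THF, 65 °C
Reagents that add atoms: none
Why: Sonogashira coupling of an aryl iodide with an electron-poor terminal alkyne under amine-free carbonate conditions, which avoid conjugate addition to the propiolate.

Step 3
Reactants: 5 methyl 3-{4-[(tert-butyldimethylsilyl)oxy]phenyl}prop-2-ynoate
Product: 6 methyl (Z)-3-{4-[(tert-butyldimethylsilyl)oxy]phenyl}-3-(4,4,5,5-tetramethyl-1,3,2-dioxaborolan-2-yl)prop-2-enoate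
Conditions: B2pin2, CuCl (3 mol%), Xantphos (3 mol%), NaOt-Bu (6 mol%), MeOH (2 equiv), THF, rt
Reagents that add atoms: bis(pinacolato)diboron CC1(C)OB(OC1(C)C)B1OC(C)(C)C(C)(C)O1
Why: Copper(I)-catalysed β-borylation (formal syn-hydroboration) of an alkynoate; Cu–Bpin adds syn with boron at the β-carbon and methanol protonates the α-carbon with retention, which places the ester cis to the aryl ring.

Step 4
Reactants: 6 methyl (Z)-3-{4-[(tert-butyldimethylsilyl)oxy]phenyl}-3-(4,4,5,5-tetramethyl-1,3,2-dioxaborolan-2-yl)prop-2-enoate; 2 2-bromo-3,4,5-tris(benzyloxy)benzaldehyde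
Product: 7 methyl (E)-3-{4-[(tert-butyldimethylsilyl)oxy]phenyl}-3-[2,3,4-tris(benzyloxy)-6-formylphenyl]prop-2-enoate (ester cis to the siloxyphenyl ring)
Conditions: Pd(OAc)2 (5 mol%), SPhos (10 mol%), K3PO4, toluene/H2O (10:1), 80 °C
Reagents that add atoms: none
Why: Suzuki–Miyaura coupling of an alkenyl boronate with a hindered aryl bromide using a dialkylbiarylphosphine ligand; it proceeds with retention of alkene geometry, so the ester stays cis to the siloxyphenyl ring.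

Step 5
Reactants: 7 methyl (E)-3-{4-[(tert-butyldimethylsilyl)oxy]phenyl}-3-[2,3,4-tris(benzyloxy)-6-formylphenyl]prop-2-enoate
Product: 8 (E)-3-(4-hydroxyphenyl)-3-[2,3,4-tris(benzyloxy)-6-formylphenyl]prop-2-enoic acid (CO2H cis to the hydroxyphenyl ring)
Conditions: LiOH·H2O, THF/MeOH/H2O, rt; then 1 M HCl to pH 3, 0 °C
Reagents that add atoms: lithium hydroxide [Li+].[OH-]
Why: Saponification of the methyl ester with concurrent cleavage of the base-labile aryl silyl ether; the non-enolisable aldehyde and the alkene geometry should survive hydroxide at room temperature.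

Step 6
Reactants: 8 (E)-3-(4-hydroxyphenyl)-3-[2,3,4-tris(benzyloxy)-6-formylphenyl]prop-2-enoic acid
Product: 10 7-hydroxy-4-[2,3,4-tris(benzyloxy)-6-formylphenyl]-2H-chromen-2-one, via spiro-butenolide dienone 9 (not isolated)
Conditions: PhI(OAc)2 (1.05 equiv), HFIP/CH2Cl2, 0 °C; then TFA, 0 °C → rt
Reagents that add atoms: none
Why: Proposed new method: iodine(III) converts the phenol into an O-bound λ3-iodane that ionises to a phenoxenium-type species, and the carboxyl group, held cis to the ring by the alkene, attacks the para carbon C4a (5-exo closure at the dearomatised ring) to give spirolactone 9; acid then activates the cross-conjugated dienone, the lactone C–O bond shifts from C4a to the neighbouring C8a (1,2-acyloxy shift of the dienone–phenol type, through a bridged acyloxonium transition state or through conjugate addition of the medium at C8a, transacylation and elimination) and proton loss rearomatises the ring, so the five-membered spirolactone becomes the six-membered pyranone ring with the free hydroxyl para to C4a. The closest known reaction types are the iodine(III)-mediated dearomatising spirolactonisation of para-hydroxyaryl carboxylic acids (including biaryl-2-carboxylic acids, of which 8 is the vinylogue) and the acid-promoted dienone–phenol rearrangement of para-quinol esters and spirodienone lactones with oxygen migration to resorcinol-type products; combining them on a cis-3-(4-hydroxyphenyl)acrylic acid is the extrapolation. No stereocentre is formed: 9 is achiral and the C4–aryl axis of 10 is carried as rotamers. The selectivity needed is O- over C-migration, because a shift of C4 would give the 6-hydroxy isomer; it should be secured because C4 is the sp2 β-carbon of an enoate, whose shift would place positive charge next to the lactone carbonyl and which cannot ionise as a benzylic cation, while the two ortho carbons are equivalent so the direction of the shift does not matter. The drive comes from rearomatisation and from forming the conjugated coumarin.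

Step 7
Reactants: 10 7-hydroxy-4-[2,3,4-tris(benzyloxy)-6-formylphenyl]-2H-chromen-2-one
Product: 11 7-(benzyloxy)-4-[2,3,4-tris(benzyloxy)-6-formylphenyl]-2H-chromen-2-one
Conditions: BnBr, K2CO3, DMF, rt
Reagents that add atoms: benzyl bromide BrCc1ccccc1
Why: Williamson ether synthesis on the only acidic OH; the coumarin and the aldehyde tolerate K2CO3/DMF.

Step 8
Reactants: 11 7-(benzyloxy)-4-[2,3,4-tris(benzyloxy)-6-formylphenyl]-2H-chromen-2-one
Product: 12 7-(benzyloxy)-4-[2,3,4-tris(benzyloxy)-6-(1,3-dioxolan-2-yl)phenyl]-2H-chromen-2-one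
Conditions: HOCH2CH2OH, p-TsOH·H2O (cat.), toluene, reflux (Dean–Stark)
Reagents that add atoms: ethylene glycol OCCO
Why: Acid-catalysed acetalisation with azeotropic removal of water masks the aldehyde for the hydride and borane steps; the coumarin lactone is inert.

Step 9
Reactants: 12 7-(benzyloxy)-4-[2,3,4-tris(benzyloxy)-6-(1,3-dioxolan-2-yl)phenyl]-2H-chromen-2-one
Product: 13 7-(benzyloxy)-4-[2,3,4-tris(benzyloxy)-6-(1,3-dioxolan-2-yl)phenyl]-2H-chromen-2-ol (racemic lactol)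
Conditions: DIBAL-H (1.1 equiv), CH2Cl2, −78 °C; Rochelle salt work-up
Reagents that add atoms: none
Why: Partial reduction of the unsaturated lactone with DIBAL-H at −78 °C should stop at the aluminium lactolate and give the 2H-chromen-2-ol on work-up; benzyl ethers and the dioxolane are inert.

Step 10
Reactants: 13 7-(benzyloxy)-4-[2,3,4-tris(benzyloxy)-6-(1,3-dioxolan-2-yl)phenyl]-2H-chromen-2-ol
Product: 14 7-(benzyloxy)-2-ethoxy-4-[2,3,4-tris(benzyloxy)-6-(1,3-dioxolan-2-yl)phenyl]-2H-chromene (racemic at C2)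
Conditions: EtOH, PPTS (cat.), 3 Å MS, rt
Reagents that add atoms: ethanol CCO
Why: Acid-catalysed acetal formation through the aromatic benzopyrylium ion, which forms far more readily than the dioxolane ionises, so the aryl acetal should stay intact under PPTS.

Step 11
Reactants: 14 7-(benzyloxy)-2-ethoxy-4-[2,3,4-tris(benzyloxy)-6-(1,3-dioxolan-2-yl)phenyl]-2H-chromene; 15 [3,4-bis(benzyloxy)phenyl]boronic acid
Product: 16 (2S)-7-(benzyloxy)-2-[3,4-bis(benzyloxy)phenyl]-4-[2,3,4-tris(benzyloxy)-6-(1,3-dioxolan-2-yl)phenyl]-2H-chromene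
Conditions: chiral tartaric-acid-derived diol–amide catalyst (10 mol%), Yb(OTf)3 (5 mol%), EtOAc, −40 °C
Reagents that add atoms: none
Why: Catalytic enantioselective addition of an aryl boron nucleophile to the benzopyrylium ion generated from the chromene acetal (chiral diol–boronate/Lewis acid catalysis); the catalyst directs the aryl group to the Re face of C2 and sets (2S), while C4 is blocked by its aryl group.

Step 12
Reactants: 16 (2S)-7-(benzyloxy)-2-[3,4-bis(benzyloxy)phenyl]-4-[2,3,4-tris(benzyloxy)-6-(1,3-dioxolan-2-yl)phenyl]-2H-chromene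
Product: 18 (2R,3S,4S)-7-(benzyloxy)-2-[3,4-bis(benzyloxy)phenyl]-4-[2,3,4-tris(benzyloxy)-6-(1,3-dioxolan-2-yl)phenyl]-3,4-dihydro-2H-chromen-3-ol, via C3-alkylborane 17 (not isolated)
Conditions: BH3·THF, THF, 0 °C → rt; then 3 M NaOH, 30% H2O2, 0 °C → rt
Reagents that add atoms: borane (boron of 17 only) B; hydrogen peroxide OO
Why: Hydroboration–oxidation of the trisubstituted styrenic alkene; boron adds to C3 anti to the C2 aryl group and hydrogen to C4 on the same face (syn addition), so C3 and C4 are set from C2 as 2,3-trans-3,4-trans, and the C–B bond is oxidised with retention.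

Step 13
Reactants: 18 (2R,3S,4S)-7-(benzyloxy)-2-[3,4-bis(benzyloxy)phenyl]-4-[2,3,4-tris(benzyloxy)-6-(1,3-dioxolan-2-yl)phenyl]-3,4-dihydro-2H-chromen-3-ol
Product: 19 (2R,3S,4S)-3,7-bis(benzyloxy)-2-[3,4-bis(benzyloxy)phenyl]-4-[2,3,4-tris(benzyloxy)-6-(1,3-dioxolan-2-yl)phenyl]-3,4-dihydro-2H-chromene
Conditions: NaH, BnBr, n-Bu4NI (cat.), DMF, 0 °C → rt
Reagents that add atoms: benzyl bromide BrCc1ccccc1
Why: Williamson benzylation of the secondary alcohol prevents hemiacetal formation with the aldehyde released in the next step.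

Step 14
Reactants: 19 (2R,3S,4S)-3,7-bis(benzyloxy)-2-[3,4-bis(benzyloxy)phenyl]-4-[2,3,4-tris(benzyloxy)-6-(1,3-dioxolan-2-yl)phenyl]-3,4-dihydro-2H-chromene
Product: 20 2-[(2R,3S,4S)-3,7-bis(benzyloxy)-2-[3,4-bis(benzyloxy)phenyl]-3,4-dihydro-2H-chromen-4-yl]-3,4,5-tris(benzyloxy)benzaldehyde
Conditions: 1 M HCl, THF, rt
Reagents that add atoms: water O
Why: Mild aqueous acid hydrolysis of the dioxolane; the fully O-benzylated flavan has no free phenol and should be stable to dilute acid.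

Step 15
Reactants: 20 2-[(2R,3S,4S)-3,7-bis(benzyloxy)-2-[3,4-bis(benzyloxy)phenyl]-3,4-dihydro-2H-chromen-4-yl]-3,4,5-tris(benzyloxy)benzaldehyde; 21 1-[4-(benzyloxy)-2-hydroxyphenyl]ethan-1-one
Product: 22 (E)-1-[4-(benzyloxy)-2-hydroxyphenyl]-3-{2-[(2R,3S,4S)-3,7-bis(benzyloxy)-2-[3,4-bis(benzyloxy)phenyl]-3,4-dihydro-2H-chromen-4-yl]-3,4,5-tris(benzyloxy)phenyl}prop-2-en-1-one
Conditions: KOH, EtOH/THF, rt
Reagents that add atoms: none
Why: Claisen–Schmidt aldol condensation of the non-enolisable aldehyde with the 2'-hydroxyacetophenone gives the (E)-chalcone; no flavan stereocentre is acidic under these conditions.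

Step 16
Reactants: 22 (E)-1-[4-(benzyloxy)-2-hydroxyphenyl]-3-{2-[(2R,3S,4S)-3,7-bis(benzyloxy)-2-[3,4-bis(benzyloxy)phenyl]-3,4-dihydro-2H-chromen-4-yl]-3,4,5-tris(benzyloxy)phenyl}prop-2-en-1-one
Product: 24 7-(benzyloxy)-2-{2-[(2R,3S,4S)-3,7-bis(benzyloxy)-2-[3,4-bis(benzyloxy)phenyl]-3,4-dihydro-2H-chromen-4-yl]-3,4,5-tris(benzyloxy)phenyl}-3-hydroxy-4H-chromen-4-one, via dihydroflavonol 23 (not isolated)
Conditions: 30% H2O2, 2 M NaOH, MeOH/THF, 0 °C → rt
Reagents that add atoms: hydrogen peroxide OO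
Why: Algar–Flynn–Oyamada reaction; alkaline hydrogen peroxide oxidises the enone while the phenoxide closes the pyranone ring to the dihydroflavonol, which is dehydrogenated in the same pot to the flavonol.

Step 17
Reactants: 24 7-(benzyloxy)-2-{2-[(2R,3S,4S)-3,7-bis(benzyloxy)-2-[3,4-bis(benzyloxy)phenyl]-3,4-dihydro-2H-chromen-4-yl]-3,4,5-tris(benzyloxy)phenyl}-3-hydroxy-4H-chromen-4-one
Product: 25 2-{2-[(2R,3S,4S)-2-(3,4-dihydroxyphenyl)-3,7-dihydroxy-3,4-dihydro-2H-chromen-4-yl]-3,4,5-trihydroxyphenyl}-3,7-dihydroxy-4H-chromen-4-one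
Conditions: H2 (1 atm), Pd(OH)2/C, THF/MeOH, rt
Reagents that add atoms: none
Why: Hydrogenolysis of the eight benzyl ethers over palladium; the flavonol enone and the flavan C–O and C–aryl bonds should not be reduced at 1 atm and room temperature.

**Compound list**

1 | 3,4,5-tris(benzyloxy)benzaldehyde | O=Cc1cc(OCc2ccccc2)c(OCc2ccccc2)c(OCc2ccccc2)c1 | starting material
2 | 2-bromo-3,4,5-tris(benzyloxy)benzaldehyde | O=Cc1cc(OCc2ccccc2)c(OCc2ccccc2)c(OCc2ccccc2)c1Br | intermediate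
3 | tert-butyl(4-iodophenoxy)dimethylsilane | CC(C)(C)[Si](C)(C)Oc1ccc(I)cc1 | starting material
4 | methyl propiolate | C#CC(=O)OC | starting material
5 | methyl 3-{4-[(tert-butyldimethylsilyl)oxy]phenyl}prop-2-ynoate | COC(=O)C#Cc1ccc(O[Si](C)(C)C(C)(C)C)cc1 | intermediate
6 | methyl (Z)-3-{4-[(tert-butyldimethylsilyl)oxy]phenyl}-3-(4,4,5,5-tetramethyl-1,3,2-dioxaborolan-2-yl)prop-2-enoate | COC(=O)/C=C(/B1OC(C)(C)C(C)(C)O1)c1ccc(O[Si](C)(C)C(C)(C)C)cc1 | intermediate
7 | methyl (E)-3-{4-[(tert-butyldimethylsilyl)oxy]phenyl}-3-[2,3,4-tris(benzyloxy)-6-formylphenyl]prop-2-enoate | COC(=O)/C=C(/c1c(C=O)cc(OCc2ccccc2)c(OCc2ccccc2)c1OCc1ccccc1)c1ccc(O[Si](C)(C)C(C)(C)C)cc1 | intermediate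
8 | (E)-3-(4-hydroxyphenyl)-3-[2,3,4-tris(benzyloxy)-6-formylphenyl]prop-2-enoic acid | OC(=O)/C=C(/c1c(C=O)cc(OCc2ccccc2)c(OCc2ccccc2)c1OCc1ccccc1)c1ccc(O)cc1 | intermediate
9 | 4-[2,3,4-tris(benzyloxy)-6-formylphenyl]-1-oxaspiro[4.5]deca-3,6,9-triene-2,8-dione (achiral; not isolated) | O=Cc1cc(OCc2ccccc2)c(OCc2ccccc2)c(OCc2ccccc2)c1C1=CC(=O)OC12C=CC(=O)C=C2 | intermediate
10 | 7-hydroxy-4-[2,3,4-tris(benzyloxy)-6-formylphenyl]-2H-chromen-2-one | O=Cc1cc(OCc2ccccc2)c(OCc2ccccc2)c(OCc2ccccc2)c1C1=CC(=O)Oc2cc(O)ccc12 | intermediate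
11 | 7-(benzyloxy)-4-[2,3,4-tris(benzyloxy)-6-formylphenyl]-2H-chromen-2-one | O=Cc1cc(OCc2ccccc2)c(OCc2ccccc2)c(OCc2ccccc2)c1C1=CC(=O)Oc2cc(OCc3ccccc3)ccc12 | intermediate
12 | 7-(benzyloxy)-4-[2,3,4-tris(benzyloxy)-6-(1,3-dioxolan-2-yl)phenyl]-2H-chromen-2-one | O1CCOC1c1cc(OCc2ccccc2)c(OCc2ccccc2)c(OCc2ccccc2)c1C1=CC(=O)Oc2cc(OCc3ccccc3)ccc12 | intermediate
13 | 7-(benzyloxy)-4-[2,3,4-tris(benzyloxy)-6-(1,3-dioxolan-2-yl)phenyl]-2H-chromen-2-ol (racemic at C2) | O1CCOC1c1cc(OCc2ccccc2)c(OCc2ccccc2)c(OCc2ccccc2)c1C1=CC(O)Oc2cc(OCc3ccccc3)ccc12 | intermediate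
14 | 7-(benzyloxy)-2-ethoxy-4-[2,3,4-tris(benzyloxy)-6-(1,3-dioxolan-2-yl)phenyl]-2H-chromene (racemic at C2) | O1CCOC1c1cc(OCc2ccccc2)c(OCc2ccccc2)c(OCc2ccccc2)c1C1=CC(OCC)Oc2cc(OCc3ccccc3)ccc12 | intermediate
15 | [3,4-bis(benzyloxy)phenyl]boronic acid | OB(O)c1ccc(OCc2ccccc2)c(OCc2ccccc2)c1 | starting material
16 | (2S)-7-(benzyloxy)-2-[3,4-bis(benzyloxy)phenyl]-4-[2,3,4-tris(benzyloxy)-6-(1,3-dioxolan-2-yl)phenyl]-2H-chromene | O1CCOC1c1cc(OCc2ccccc2)c(OCc2ccccc2)c(OCc2ccccc2)c1C1=C[C@@H](c2ccc(OCc3ccccc3)c(OCc3ccccc3)c2)Oc2cc(OCc3ccccc3)ccc12 | intermediate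
17 | [(2S,3S,4S)-7-(benzyloxy)-2-[3,4-bis(benzyloxy)phenyl]-4-[2,3,4-tris(benzyloxy)-6-(1,3-dioxolan-2-yl)phenyl]-3,4-dihydro-2H-chromen-3-yl]borane (boron on C3 trans to both aryl groups; not isolated) | O1CCOC1c1cc(OCc2ccccc2)c(OCc2ccccc2)c(OCc2ccccc2)c1[C@@H]1c2ccc(OCc3ccccc3)cc2O[C@H](c2ccc(OCc3ccccc3)c(OCc3ccccc3)c2)[C@H]1B | intermediate
18 | (2R,3S,4S)-7-(benzyloxy)-2-[3,4-bis(benzyloxy)phenyl]-4-[2,3,4-tris(benzyloxy)-6-(1,3-dioxolan-2-yl)phenyl]-3,4-dihydro-2H-chromen-3-ol | O1CCOC1c1cc(OCc2ccccc2)c(OCc2ccccc2)c(OCc2ccccc2)c1[C@@H]1c2ccc(OCc3ccccc3)cc2O[C@H](c2ccc(OCc3ccccc3)c(OCc3ccccc3)c2)[C@H]1O | intermediate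
19 | (2R,3S,4S)-3,7-bis(benzyloxy)-2-[3,4-bis(benzyloxy)phenyl]-4-[2,3,4-tris(benzyloxy)-6-(1,3-dioxolan-2-yl)phenyl]-3,4-dihydro-2H-chromene | O1CCOC1c1cc(OCc2ccccc2)c(OCc2ccccc2)c(OCc2ccccc2)c1[C@@H]1c2ccc(OCc3ccccc3)cc2O[C@H](c2ccc(OCc3ccccc3)c(OCc3ccccc3)c2)[C@H]1OCc1ccccc1 | intermediate
20 | 2-[(2R,3S,4S)-3,7-bis(benzyloxy)-2-[3,4-bis(benzyloxy)phenyl]-3,4-dihydro-2H-chromen-4-yl]-3,4,5-tris(benzyloxy)benzaldehyde | O=Cc1cc(OCc2ccccc2)c(OCc2ccccc2)c(OCc2ccccc2)c1[C@@H]1c2ccc(OCc3ccccc3)cc2O[C@H](c2ccc(OCc3ccccc3)c(OCc3ccccc3)c2)[C@H]1OCc1ccccc1 | intermediate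
21 | 1-[4-(benzyloxy)-2-hydroxyphenyl]ethan-1-one | CC(=O)c1ccc(OCc2ccccc2)cc1O | starting material
22 | (E)-1-[4-(benzyloxy)-2-hydroxyphenyl]-3-{2-[(2R,3S,4S)-3,7-bis(benzyloxy)-2-[3,4-bis(benzyloxy)phenyl]-3,4-dihydro-2H-chromen-4-yl]-3,4,5-tris(benzyloxy)phenyl}prop-2-en-1-one | O=C(/C=C/c1cc(OCc2ccccc2)c(OCc2ccccc2)c(OCc2ccccc2)c1[C@@H]1c2ccc(OCc3ccccc3)cc2O[C@H](c2ccc(OCc3ccccc3)c(OCc3ccccc3)c2)[C@H]1OCc1ccccc1)c1ccc(OCc2ccccc2)cc1O | intermediate
23 | 7-(benzyloxy)-2-{2-[(2R,3S,4S)-3,7-bis(benzyloxy)-2-[3,4-bis(benzyloxy)phenyl]-3,4-dihydro-2H-chromen-4-yl]-3,4,5-tris(benzyloxy)phenyl}-3-hydroxy-2,3-dihydro-4H-chromen-4-one (2,3-trans at the new centres, diastereomer mixture; not isolated) | O=C1C(O)C(c2cc(OCc3ccccc3)c(OCc3ccccc3)c(OCc3ccccc3)c2[C@@H]2c3ccc(OCc4ccccc4)cc3O[C@H](c3ccc(OCc4ccccc4)c(OCc4ccccc4)c3)[C@H]2OCc2ccccc2)Oc2cc(OCc3ccccc3)ccc12 | intermediate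
24 | 7-(benzyloxy)-2-{2-[(2R,3S,4S)-3,7-bis(benzyloxy)-2-[3,4-bis(benzyloxy)phenyl]-3,4-dihydro-2H-chromen-4-yl]-3,4,5-tris(benzyloxy)phenyl}-3-hydroxy-4H-chromen-4-one | O=c1c(O)c(-c2cc(OCc3ccccc3)c(OCc3ccccc3)c(OCc3ccccc3)c2[C@@H]2c3ccc(OCc4ccccc4)cc3O[C@H](c3ccc(OCc4ccccc4)c(OCc4ccccc4)c3)[C@H]2OCc2ccccc2)oc2cc(OCc3ccccc3)ccc12 | intermediate
25 | 2-{2-[(2R,3S,4S)-2-(3,4-dihydroxyphenyl)-3,7-dihydroxy-3,4-dihydro-2H-chromen-4-yl]-3,4,5-trihydroxyphenyl}-3,7-dihydroxy-4H-chromen-4-one | O=c1c(O)c(-c2cc(O)c(O)c(O)c2[C@@H]2c3ccc(O)cc3O[C@H](c3ccc(O)c(O)c3)[C@H]2O)oc2cc(O)ccc12 | target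

**Step count and risks**

Total step count: 17. Longest linear sequence: 16 steps (3 + 4 → 25, steps 2–17).

Steps most likely to fail:

1. Step 6 (Proposed new method). The wrong bond may migrate (shift of C4 instead of the lactone oxygen, giving the 6-hydroxy isomer), the spirolactone may fail to rearrange, or the liberated phenol may be oxidised further. Fallback with known chemistry, setting out from 2 and returning at 10: Sonogashira coupling of 2 with ethyl propiolate (Pd(PPh3)2Cl2, CuI, K2CO3, THF) should give ethyl 3-[2,3,4-tris(benzyloxy)-6-formylphenyl]prop-2-ynoate F1. Palladium(II)-catalysed hydroarylation of F1 with resorcinol (Pd(OAc)2 cat., TFA/CH2Cl2, rt) adds the resorcinol C4–H across the alkyne in a trans sense, and the ortho hydroxyl lactonises to give 10 directly. This replaces steps 2–6.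

2. Step 11. Enantiocontrol may be lost, ionisation or aryl transfer may be sluggish on the 4-aryl, acetal-bearing substrate, or the electron-rich 2-aryl-2H-chromene may racemise under Lewis acid. Fallback setting out from 12 and returning at 18, with the stereochemistry started at C4 instead of C2: copper hydride-catalysed asymmetric conjugate reduction of coumarin 12 (Cu(OAc)2·H2O, DTBM-SEGPHOS enantiomer delivering hydride to the Re face of C4, (EtO)2MeSiH, t-BuOH, toluene, rt to 40 °C so that the aryl axis equilibrates) should give (4S)-7-(benzyloxy)-4-[2,3,4-tris(benzyloxy)-6-(1,3-dioxolan-2-yl)phenyl]-3,4-dihydro-2H-chromen-2-one F2. Enolisation and O-phosphorylation (KHMDS, (PhO)2P(O)Cl, THF/HMPA, −78 °C) give the ketene acetal phosphate (4S)-7-(benzyloxy)-4-[2,3,4-tris(benzyloxy)-6-(1,3-dioxolan-2-yl)phenyl]-4H-chromen-2-yl diphenyl phosphate F3. Suzuki coupling with 15 (Pd(PPh3)4, aq. Na2CO3, DME, 60 °C) gives (4S)-7-(benzyloxy)-2-[3,4-bis(benzyloxy)phenyl]-4-[2,3,4-tris(benzyloxy)-6-(1,3-dioxolan-2-yl)phenyl]-4H-chromene F4. Hydroboration–oxidation under the conditions of step 12 adds boron to C3 anti to the C4 aryl group and hydrogen to C2 on the same face, and gives 18 through the same borane 17.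

3. Step 16. The hindered ortho-substituted chalcone may give the aurone instead, or the oxidative cyclisation may stay incomplete. Fallback setting out from 22 and returning at 24: oxidative cyclisation of 22 with catalytic iodine in DMSO at 130 °C should give the flavone 7-(benzyloxy)-2-{2-[(2R,3S,4S)-3,7-bis(benzyloxy)-2-[3,4-bis(benzyloxy)phenyl]-3,4-dihydro-2H-chromen-4-yl]-3,4,5-tris(benzyloxy)phenyl}-4H-chromen-4-one F5. C3-lithiation of F5 (LDA, THF, −78 °C), trapping with B(OMe)3 and oxidation with H2O2/AcOH then install the 3-hydroxyl and give 24.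

Further compounds
F1 | step 6 | ethyl 3-[2,3,4-tris(benzyloxy)-6-formylphenyl]prop-2-ynoate | CCOC(=O)C#Cc1c(C=O)cc(OCc2ccccc2)c(OCc2ccccc2)c1OCc1ccccc1
F2 | step 11 | (4S)-7-(benzyloxy)-4-[2,3,4-tris(benzyloxy)-6-(1,3-dioxolan-2-yl)phenyl]-3,4-dihydro-2H-chromen-2-one | O1CCOC1c1cc(OCc2ccccc2)c(OCc2ccccc2)c(OCc2ccccc2)c1[C@H]1CC(=O)Oc2cc(OCc3ccccc3)ccc12
F3 | step 11 | (4S)-7-(benzyloxy)-4-[2,3,4-tris(benzyloxy)-6-(1,3-dioxolan-2-yl)phenyl]-4H-chromen-2-yl diphenyl phosphate | O1CCOC1c1cc(OCc2ccccc2)c(OCc2ccccc2)c(OCc2ccccc2)c1[C@H]1C=C(OP(=O)(Oc2ccccc2)Oc2ccccc2)Oc2cc(OCc3ccccc3)ccc12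
F4 | step 11 | (4S)-7-(benzyloxy)-2-[3,4-bis(benzyloxy)phenyl]-4-[2,3,4-tris(benzyloxy)-6-(1,3-dioxolan-2-yl)phenyl]-4H-chromene | O1CCOC1c1cc(OCc2ccccc2)c(OCc2ccccc2)c(OCc2ccccc2)c1[C@H]1C=C(c2ccc(OCc3ccccc3)c(OCc3ccccc3)c2)Oc2cc(OCc3ccccc3)ccc12
F5 | step 16 | 7-(benzyloxy)-2-{2-[(2R,3S,4S)-3,7-bis(benzyloxy)-2-[3,4-bis(benzyloxy)phenyl]-3,4-dihydro-2H-chromen-4-yl]-3,4,5-tris(benzyloxy)phenyl}-4H-chromen-4-one | O=c1cc(-c2cc(OCc3ccccc3)c(OCc3ccccc3)c(OCc3ccccc3)c2[C@@H]2c3ccc(OCc4ccccc4)cc3O[C@H](c3ccc(OCc4ccccc4)c(OCc4ccccc4)c3)[C@H]2OCc2ccccc2)oc2cc(OCc3ccccc3)ccc12
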